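**Retrosynthetic overview**

1. Numbering used throughout: ring C1 (bears the side chain), C2 (CH2), C3/C4 (epoxide, CH3 on C4), C5 and C6 (angelate carbons, C6 next to C1); chain C7 (=CH2), C8 (CHOAc), C9, C10=C11. The acetate and then the C7–C8 bond are disconnected: 2-iodo-1-alkene 14 plus 4-methylpent-3-enal by an asymmetric Ni/Cr (Nozaki–Hiyama–Kishi) coupling. This is possible because C8 is a carbinol carbon bonded directly to C7, the inner carbon of the C7=CH2 methylidene.
2. The C7–I bond comes from a C7–Si bond in a temporary ring. O6, C6, C1 and C7 are cis-1,2 on the cyclohexane, so they can be closed through SiMe2 to a five-membered 1-oxa-2-silacyclopentane by a tethered 5-exo vinyl-radical cyclisation. That ring sets C1 and marks C7, and is opened again by iododesilylation.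
3. The epoxide comes from the C3=C4 alkene by epoxidation directed by the free O5–H. The cis C5/C6 diol and the six-membered ring itself come from dioxygenase cis-dihydroxylation of 4-iodotoluene; iodine steers the enzyme and is then removed.
4. Ring order: carbocycle taken from the arene (no carbocyclisation); temporary oxasilolane closed (step 5); epoxide (step 6); oxasilolane opened (step 7). Both angelates go on before the key step and the acetate after it; no protecting group is used.

Key step: step 10

Remark (assumption): the sense of induction of the oxazoline–sulfonamide chromium ligand in step 10 is not derived here; the ligand antipode that leads to the (8S)-carbinol would be fixed by one model coupling.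
Remark: (1-bromoethenyl)chlorodimethylsilane is made in step 3 because its commercial supply is uncertain.

**Route**

Step 1
Reactants: 1 4-iodotoluene
Product: 2 (1S,2S)-3-iodo-6-methylcyclohexa-3,5-diene-1,2-diol
Conditions: Pseudomonas putida UV4 whole cells (toluene dioxygenase, no diol dehydrogenase), glucose, phosphate buffer pH 7, air, 30 °C
Reagents that add atoms: dioxygen, O=O
Why: Toluene-dioxygenase arene cis-dihydroxylation should deliver both oxygens from one face to the ring bond flanking the larger iodine substituent, which fixes the two carbinol centres (later C5 and C6) in the absolute sense that toluene itself would not give.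

Step 2
Reactants: 2 (1S,2S)-3-iodo-6-methylcyclohexa-3,5-diene-1,2-diol
Product: 3 (1R,2S)-3-methylcyclohexa-3,5-diene-1,2-diol
Conditions: Pd(OAc)2 (cat.), PPh3, HCO2H, Et3N, DMF, 40 °C
Reagents that add atoms: none
Why: Palladium-catalysed formate reduction of an alkenyl iodide (oxidative addition, decarboxylation of the Pd formate, C–H reductive elimination) should remove the directing iodine under buffered conditions that neither touch the stereocentres nor dehydrate the diene diol to a phenol.

Step 3
Reactants: 4 chlorodimethyl(vinyl)silane
Product: 6 (1-bromoethenyl)chlorodimethylsilane, via chloro(1,2-dibromoethyl)dimethylsilane 5 (not isolated)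
Conditions: Br2, CH2Cl2, –78 °C; then Et3N, reflux; distillation
Reagents that add atoms: bromine, BrBr
Why: Bromine addition to a vinylsilane followed by base-induced dehydrobromination (the α-hydrogen is acidified by silicon and bromine) is the standard entry to α-bromovinylsilanes, and a tertiary amine should leave the Si–Cl bond intact.

Step 4
Reactants: 3 (1R,2S)-3-methylcyclohexa-3,5-diene-1,2-diol; 6 (1-bromoethenyl)chlorodimethylsilane
Product: 7 (1S,6R)-6-{[(1-bromoethenyl)dimethylsilyl]oxy}-2-methylcyclohexa-2,4-dien-1-ol
Conditions: Et3N, CH2Cl2, –78 °C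
Reagents that add atoms: none
Why: Kinetic O-silylation should take the less hindered hydroxyl (O6, flanked by the unsubstituted alkene carbon rather than the methyl-bearing one); no stereocentre changes.

Step 5
Reactants: 7 bromovinylsilyl ether
Product: 8 cis-fused silacycle (2,2,6-trimethyl-3-methylidene-2,3,3a,4,7,7a-hexahydro-1,2-benzoxasilol-7-ol)
Conditions: Bu3SnH (slow addition), AIBN (cat.), PhH, 80 °C
Reagents that add atoms: none
Why: In this silicon-tethered radical cyclisation (Nishiyama–Stork type) the α-silylvinyl radical should add 5-exo to the near diene carbon on the face of the tethering oxygen, which sets C1 cis to O6, and the resulting allyl radical should take hydrogen at its less hindered secondary end C2 so that the trisubstituted C3=C4 alkene remains.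

Step 6
Reactants: 8 cis-fused silacycle
Product: 9 epoxy silacycle
Conditions: VO(acac)2 (cat.), t-BuOOH, CH2Cl2, 0 °C to rt
Reagents that add atoms: tert-butyl hydroperoxide, CC(C)(C)OO
Why: Vanadium-catalysed hydroxyl-directed epoxidation of the cyclic allylic alcohol should deliver oxygen syn to the C5 hydroxyl and so set C3 and C4, while the vinylsilane alkene, which has no free allylic hydroxyl, is left.

Step 7
Reactants: 9 epoxy silacycle
Product: 11 iodoalkene epoxy diol, via N-silylsuccinimide 10 (not isolated)
Conditions: NIS, MeCN–ClCH2CN (4:1), 0 °C, dark; then K2CO3 (cat.), MeOH, 0 °C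
Reagents that add atoms: N-iodosuccinimide, O=C1CCC(=O)N1I
Why: Electrophilic ipso-iododesilylation (iodonium formation at the vinylsilane, loss of silicon from the same carbon to succinimide) should give the 2-iodo-1-alkene, and methanolysis then cleaves the remaining labile dimethylsilyl ether; no stereocentre is involved.

Step 8
Reactants: 11 iodoalkene epoxy diol; 12 angelic acid (two equivalents incorporated)
Product: 14 iodoalkene bis-angelate, via mixed anhydride 13 (not isolated)
Conditions: 2,4,6-trichlorobenzoyl chloride, Et3N, PhMe, rt; then 11, 80 °C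
Reagents that add atoms: none
Why: Yamaguchi-type esterification through the mixed anhydride should acylate both secondary hydroxyls at the less hindered angeloyl carbonyl without a nucleophilic catalyst, which keeps the Z-alkene from isomerising to the tiglate.

Step 9
Reactants: 15 4-methylpent-3-en-1-ol
Product: 16 4-methylpent-3-enal
Conditions: Dess–Martin periodinane, NaHCO3, CH2Cl2, 0 °C; used at once as a solution
Reagents that add atoms: none
Why: Buffered Dess–Martin oxidation should give the β,γ-unsaturated aldehyde without acid or base that would move the alkene into conjugation.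

Step 10
Reactants: 14 iodoalkene bis-angelate; 16 4-methylpent-3-enal
Product: 19 (8S)-allylic alcohol, via alkenylchromium(III) species 17 (not isolated), via chromium(III) alkoxide 18 (not isolated)
Conditions: CrCl2, N-[2-(4-isopropyl-4,5-dihydrooxazol-2-yl)-6-methylphenyl]methanesulfonamide (antipode chosen for 8S), Et3N, NiCl2 (cat.), THF, rt; aqueous work-up
Reagents that add atoms: none
Why: Ni(0) inserts into the C7–I bond and hands the alkenyl group to Cr(III) (17), and the alkenylchromium adds to the aldehyde carbonyl inside the chiral sulfonamide–Cr(III) complex to give alkoxide 18, freed on work-up; the closest known reaction type is the asymmetric Ni/Cr-mediated (Nozaki–Hiyama–Kishi) coupling of 2-iodo-1-alkenes with aldehydes to 2-substituted allylic alcohols. No ring is closed in this step. The one new stereocentre, C8, is set by the ligand on chromium (reagent control), which has to override any bias from the C1 stereocentre next to the metal-bearing carbon. The step needs chemoselectivity for the aldehyde over two enoate esters and an epoxide, which the low basicity and low ester and epoxide reactivity of alkenylchromium(III) secure, and it needs the β,γ-unsaturated aldehyde to be captured before it moves into conjugation, which the near-neutral medium and an excess of freshly made 16 secure. In one operation it completes the carbon skeleton, turns the C–I bond into the methylidene-bearing C7–C8 bond and sets the last stereocentre on a substrate without protecting groups, so that only acetylation remains.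

Step 11
Reactants: 19 (8S)-allylic alcohol
Product: 20 CNP0188566.2
Conditions: Ac2O, pyridine, CH2Cl2, 0 °C
Reagents that add atoms: acetic anhydride, CC(=O)OC(C)=O
Why: Standard acylation of the only free hydroxyl proceeds with retention at C8, and a short reaction at 0 °C without a nucleophilic catalyst should avoid Z-to-E isomerisation of the angelates.

**Compound list**

1 | 4-iodotoluene | Cc1ccc(I)cc1 | starting material
2 | (1S,2S)-3-iodo-6-methylcyclohexa-3,5-diene-1,2-diol (cis-diol, C–I next to C2) | CC1=CC=C(I)[C@@H](O)[C@H]1O | intermediate
3 | (1R,2S)-3-methylcyclohexa-3,5-diene-1,2-diol (cis-diol) | CC1=CC=C[C@@H](O)[C@H]1O | intermediate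
4 | chlorodimethyl(vinyl)silane | C=C[Si](C)(C)Cl | starting material
5 | chloro(1,2-dibromoethyl)dimethylsilane | BrCC(Br)[Si](C)(C)Cl | intermediate (not isolated)
6 | (1-bromoethenyl)chlorodimethylsilane | C=C(Br)[Si](C)(C)Cl | intermediate
7 | (1S,6R)-6-{[(1-bromoethenyl)dimethylsilyl]oxy}-2-methylcyclohexa-2,4-dien-1-ol (silyl ether on O6, free O5–H, cis) | CC1=CC=C[C@@H](O[Si](C)(C)C(Br)=C)[C@H]1O | intermediate
8 | 2,2,6-trimethyl-3-methylidene-2,3,3a,4,7,7a-hexahydro-1,2-benzoxasilol-7-ol; ring fusion cis, 7-OH on the same face as O1 and C3 | C=C1[C@@H]2CC=C(C)[C@H](O)[C@@H]2O[Si]1(C)C | intermediate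
9 | 5,6-epoxide of 8; epoxide oxygen on the same face as 7-OH, O1 and C3 | C=C1[C@@H]2C[C@@H]3O[C@]3(C)[C@H](O)[C@@H]2O[Si]1(C)C | intermediate
10 | N-silylsuccinimide: 11 carrying an O6–SiMe2–N(succinimidyl) group | C=C(I)[C@@H]1C[C@@H]2O[C@]2(C)[C@H](O)[C@@H]1O[Si](C)(C)N3C(=O)CCC3=O | intermediate (not isolated)
11 | all-cis 3,4-epoxy-1-(1-iodoethenyl)-4-methylcyclohexane-5,6-diol (side chain, epoxide O, 5-OH and 6-OH on one face) | C=C(I)[C@@H]1C[C@@H]2O[C@]2(C)[C@H](O)[C@@H]1O | intermediate
12 | angelic acid, (Z)-2-methylbut-2-enoic acid | C/C=C(/C)C(=O)O | starting material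
13 | angelic 2,4,6-trichlorobenzoic anhydride | C/C=C(/C)C(=O)OC(=O)c1c(Cl)cc(Cl)cc1Cl | intermediate (not isolated)
14 | 5,6-bis-O-angeloyl derivative of 11 | C=C(I)[C@@H]1C[C@@H]2O[C@]2(C)[C@H](OC(=O)/C(C)=C\C)[C@@H]1OC(=O)/C(C)=C\C | intermediate
15 | 4-methylpent-3-en-1-ol | CC(C)=CCCO | starting material
16 | 4-methylpent-3-enal | CC(C)=CCC=O | intermediate
17 | alkenylchromium(III) dichloride from 14 (drawn without the ligand) | C=C([Cr](Cl)Cl)[C@@H]1C[C@@H]2O[C@]2(C)[C@H](OC(=O)/C(C)=C\C)[C@@H]1OC(=O)/C(C)=C\C | intermediate (not isolated)
18 | chromium(III) alkoxide of 19 (drawn without the ligand) | C=C([C@H](CC=C(C)C)O[Cr](Cl)Cl)[C@@H]1C[C@@H]2O[C@]2(C)[C@H](OC(=O)/C(C)=C\C)[C@@H]1OC(=O)/C(C)=C\C | intermediate (not isolated)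
19 | (8S)-alcohol: the target lacking the acetyl group | C=C([C@H](CC=C(C)C)O)[C@@H]1C[C@@H]2O[C@]2(C)[C@H](OC(=O)/C(C)=C\C)[C@@H]1OC(=O)/C(C)=C\C | intermediate
20 | CNP0188566.2: (8S)-8-acetoxy, 5,6-bis-angeloyloxy, 3,4-epoxy compound with all ring substituents cis | C=C([C@H](CC=C(C)C)OC(C)=O)[C@@H]1C[C@@H]2O[C@]2(C)[C@H](OC(=O)/C(C)=C\C)[C@@H]1OC(=O)/C(C)=C\C | target

**Step count**

Total step count: 11. Longest linear sequence: 9 steps (1, 2, 4, 5, 6, 7, 8, 10, 11).

**Steps most likely to fail**

Step 10. The chiral chromium complex may not discriminate the aldehyde faces well enough, or the C1 stereocentre may work against it, and the β,γ-unsaturated aldehyde may drift into conjugation before it is captured. The fallback sets out from 14 (with 16) and sets C8 by reduction instead of addition. The coupling is run without the chiral ligand (CrCl2, cat. NiCl2, DMF–THF) to give the C8-epimer mixture of alcohol 19 F1. Dess–Martin oxidation gives the C8 ketone F2. Corey–Bakshi–Shibata reduction with the (R)-methyl oxazaborolidine and catecholborane at –78 °C, in which the α-branched alkenyl group acts as the large substituent, should give the (8S)-alcohol and comes back to the route at 19.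

Step 7. The electrophile or adventitious acid may attack the trisubstituted epoxide, or iodine may add across the alkene without loss of silicon. The fallback sets out from 9 and reaches the iodoalkene through the carbonyl group. Tamao–Fleming oxidation (KF, KHCO3, H2O2, THF–MeOH) cleaves the Si–C7 bond and should give the β-hydroxy methyl ketone F3. Hydrazine hydrate gives the hydrazone F4. The Barton vinyl iodide synthesis (I2, tetramethylguanidine, THF, 0 °C) should then give the 2-iodo-1-alkene and comes back to the route at 11.

Step 4. Silylation may occur at the wrong hydroxyl or at both, and the silyl group may migrate between the cis hydroxyls. The fallback sets out from 3 and fixes the regiochemistry with a cyclic acetal. Anisaldehyde dimethyl acetal and PPTS give the p-methoxybenzylidene acetal F5. DIBAL-H opening should leave the PMB group on the more hindered O5 and free O6, giving the O5-PMB ether F6. Silylation with 6 gives the bromovinylsilyl ether F7. Radical cyclisation as in step 5 gives the PMB-protected silacycle F8. DDQ removal of the PMB group comes back to the route at 8.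

**Further compounds**

F1 | step 10 | C8-epimer mixture of alcohol 19 | C=C(C(O)CC=C(C)C)[C@@H]1C[C@@H]2O[C@]2(C)[C@H](OC(=O)/C(C)=C\C)[C@@H]1OC(=O)/C(C)=C\C
F2 | step 10 | C8 ketone (cross-conjugated enone) | C=C(C(=O)CC=C(C)C)[C@@H]1C[C@@H]2O[C@]2(C)[C@H](OC(=O)/C(C)=C\C)[C@@H]1OC(=O)/C(C)=C\C
F3 | step 7 | all-cis 1-acetyl-3,4-epoxy-4-methylcyclohexane-5,6-diol | CC(=O)[C@@H]1C[C@@H]2O[C@]2(C)[C@H](O)[C@@H]1O
F4 | step 7 | hydrazone of F3 | CC(=NN)[C@@H]1C[C@@H]2O[C@]2(C)[C@H](O)[C@@H]1O
F5 | step 4 | p-methoxybenzylidene acetal of 3 | CC1=CC=C[C@H]2OC(c3ccc(OC)cc3)O[C@@H]12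
F6 | step 4 | O5-(4-methoxybenzyl) ether of 3 with free O6–H | CC1=CC=C[C@@H](O)[C@H]1OCc2ccc(OC)cc2
F7 | step 4 | O6-[(1-bromoethenyl)dimethylsilyl] ether of F6 | CC1=CC=C[C@@H](O[Si](C)(C)C(Br)=C)[C@H]1OCc2ccc(OC)cc2
F8 | step 4 | O-(4-methoxybenzyl) ether of silacycle 8 | C=C1[C@@H]2CC=C(C)[C@H](OCc3ccc(OC)cc3)[C@@H]2O[Si]1(C)C
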